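Ring B is not brought in as a benzene. It is built on the finished chromone. Its contiguous edge C3'(OH)–C4'(OMe)–C5'(prenyl)–C6'(H) corresponds to the ring oxygen and C2–C5 of 3-methoxy-4-prenylfuran. C1'–C2' corresponds to an ethynyl group on C2 of a 5,7-bis-MOM-protected 8-prenylchromone. In one operation, a (4+2) cycloaddition and the aromatising cleavage of the oxygen bridge form C2'–C3' and C1'–C6' and close ring B. The same operation releases the C3' phenol, already distinct from the C4' methyl ether. Both partners are reached by routine chemistry, and only mild acidic MOM removal follows.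

Key step: step 9

Remark: the target has no stereocentre and no stereogenic double bond, so no configuration has to be set. Abbreviations: prenyl = 3-methylbut-2-en-1-yl, MOM = methoxymethyl, fod = 6,6,7,7,8,8,8-heptafluoro-2,2-dimethyloctane-3,5-dionate.

Step 1
Reactants: 1 2,4,6-trihydroxyacetophenone; 2 prenyl bromide (1-bromo-3-methylbut-2-ene)
Product: 3 1-[2,4,6-trihydroxy-3-(3-methylbut-2-enyl)phenyl]ethanone
Conditions: KOH (1 equiv), H2O, 0 °C → rt
Reagents that add atoms: none
Why: Phenolate C-alkylation (the classical nuclear prenylation of acylphloroglucinols): in water the phenoxide oxygens are tied up by hydrogen bonding, so the soft allylic bromide is attacked by the electron-rich ring carbon C3 in an SN2 reaction, and one equivalent of 2 limits double prenylation.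

Step 2
Reactants: 3 1-[2,4,6-trihydroxy-3-(3-methylbut-2-enyl)phenyl]ethanone
Product: 4 1-[2-hydroxy-4,6-bis(methoxymethoxy)-3-(3-methylbut-2-enyl)phenyl]ethanone
Conditions: MOMCl (2.2 equiv), K2CO3, acetone, 0 °C → rt
Reagents that add atoms: chloromethyl methyl ether (MOMCl), COCCl
Why: Williamson-type O-alkylation takes the unchelated C4 hydroxyl and the less hindered ortho hydroxyl (C6, flanked by H), while the C2 hydroxyl, hemmed in by acetyl and prenyl and hydrogen-bonded to the ketone, stays free, and this is the oxygen that must become O1 of an 8-prenylchromone.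

Step 3
Reactants: 4 1-[2-hydroxy-4,6-bis(methoxymethoxy)-3-(3-methylbut-2-enyl)phenyl]ethanone; 5 diethyl oxalate
Product: 8 ethyl 5,7-bis(methoxymethoxy)-8-(3-methylbut-2-enyl)-4-oxo-4H-chromene-2-carboxylate, via diketo ester 6 (not isolated), via cyclic hemiketal 7 (not isolated)
Conditions: NaOEt, EtOH–THF, 60 °C; AcOH, extraction; then (CF3CO)2O, pyridine, CH2Cl2, 0 °C → rt
Reagents that add atoms: none
Why: Crossed Claisen condensation of the methyl ketone with the non-enolisable oxalate gives 6 in ring–chain equilibrium with 7, and activation of the hemiketal hydroxyl by the anhydride followed by E1cB elimination (the closing stage of a Kostanecki–Robinson chromone synthesis) dehydrates it without the hot mineral acid that would strip the MOM groups and endanger the prenyl group.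

Step 4
Reactants: 8 ethyl 5,7-bis(methoxymethoxy)-8-(3-methylbut-2-enyl)-4-oxo-4H-chromene-2-carboxylate
Product: 9 2-(hydroxymethyl)-5,7-bis(methoxymethoxy)-8-(3-methylbut-2-enyl)-4H-chromen-4-one
Conditions: NaBH4, EtOH–THF, 0 °C
Reagents that add atoms: none
Why: Chemoselective borohydride reduction, as known for chromone-2-carboxylates: the ester on the oxygen-bearing C2 is an activated alpha-oxygenated acrylate, whereas the C4 carbonyl is a vinylogous ester further deactivated by the O5 and O7 donors.

Step 5
Reactants: 9 2-(hydroxymethyl)-5,7-bis(methoxymethoxy)-8-(3-methylbut-2-enyl)-4H-chromen-4-one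
Product: 10 5,7-bis(methoxymethoxy)-8-(3-methylbut-2-enyl)-4-oxo-4H-chromene-2-carbaldehyde
Conditions: Dess–Martin periodinane, CH2Cl2, 0 °C → rt
Reagents that add atoms: none
Why: Dess–Martin oxidation stops at the aldehyde under nearly neutral conditions and touches neither the trisubstituted alkene nor the two acetals.

Step 6
Reactants: 10 5,7-bis(methoxymethoxy)-8-(3-methylbut-2-enyl)-4-oxo-4H-chromene-2-carbaldehyde
Product: 11 2-ethynyl-5,7-bis(methoxymethoxy)-8-(3-methylbut-2-enyl)-4H-chromen-4-one
Conditions: Me3SiCHN2 (1.1 equiv), LiN(iPr)2, THF, −78 °C; then 10, −78 → 0 °C; H2O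
Reagents that add atoms: (trimethylsilyl)diazomethane, C[Si](C)(C)C=[N+]=[N-]
Why: Colvin rearrangement: the lithiated diazo reagent adds to the aldehyde, the most electrophilic carbonyl present, and loss of Me3SiOLi and N2 with a 1,2-hydrogen shift gives the alkyne, while the aprotic medium avoids the methoxide–methanol of the Ohira–Bestmann variant, which would add to the pyrone and to the activated alkyne.

Step 7
Reactants: 12 3,4-dibromofuran; 2 prenyl bromide
Product: 14 3-bromo-4-(3-methylbut-2-enyl)furan, via 3-bromo-4-lithiofuran 13 (not isolated)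
Conditions: n-BuLi (1.0 equiv), Et2O, −78 °C; CuBr·SMe2 (10 mol %), 2, −78 → −30 °C
Reagents that add atoms: none
Why: Bromine–lithium exchange on the symmetrical dibromide is fast at −78 °C, where a 3-furyllithium does not yet isomerise to the 2-lithio isomer, and the copper-catalysed allylation is an SN2 reaction at the primary carbon of 2 because the gamma carbon is blocked by two methyl groups.

Step 8
Reactants: 14 3-bromo-4-(3-methylbut-2-enyl)furan
Product: 15 3-methoxy-4-(3-methylbut-2-enyl)furan
Conditions: NaOMe, MeOH–NMP, CuBr (10 mol %), 110 °C; basic work-up, store over K2CO3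
Reagents that add atoms: sodium methoxide, [Na+].[O-]C
Why: Ullmann-type copper-catalysed C–O coupling, as used to convert 3-halofurans and 3-bromothiophenes into their 3-methoxy derivatives, runs in a strongly basic, acid-free medium that suits the acid-labile enol-ether product and leaves the isolated trisubstituted alkene alone.

Step 9
Reactants: 11 2-ethynyl-5,7-bis(methoxymethoxy)-8-(3-methylbut-2-enyl)-4H-chromen-4-one; 15 3-methoxy-4-(3-methylbut-2-enyl)furan
Product: 17 2-[3-hydroxy-4-methoxy-5-(3-methylbut-2-enyl)phenyl]-5,7-bis(methoxymethoxy)-8-(3-methylbut-2-enyl)-4H-chromen-4-one, via oxa-bridged diene 16 (not isolated)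
Conditions: 15 (3 equiv), Eu(fod)3 (10 mol %), PhMe (1 M), 80 °C; then pyridinium p-toluenesulfonate (10 mol %), CH2Cl2, rt
Reagents that add atoms: none
Why: Proposed new method: with the oxophilic europium chelate on the C4 carbonyl lowering the LUMO, the unsubstituted furan carbon next to the methoxy group (future C3', largest HOMO coefficient) pairs with the terminal alkyne carbon (future C2', the delta position of the alkyne–C2=C3–C4=O vinylogous ynone), and ring B closes by an asynchronous intermolecular (4+2) cycloaddition that forms C2'–C3' and C1'–C6' and gives the 7-oxanorbornadiene 16 in the "para" orientation of donor and acceptor. Mild acid should then ionise only the C6'–O bond, since that cation is an oxocarbenium ion through C5'=C4'–OMe, whereas a cation at C3' would gain nothing from the methoxy group and would put charge on C1' next to the electron-poor chromone. Loss of the C3' proton aromatises ring B and leaves the former furan oxygen as the free C3' phenol beside the C4' methyl ether. The closest known reaction types are Diels–Alder additions of 3-alkoxyfurans to acetylenic ketones and esters and the acid opening of 7-oxanorbornadienes to phenols, but a 2-ethynylchromone has not been shown as the dienophile. The two bridgehead stereocentres of racemic 16 disappear on aromatisation, so no stereocontrol is required. The step needs the right orientation, the right direction of bridge opening and chemoselectivity for the alkyne over the chromone C2=C3 bond and the two prenyl alkenes: the methoxy group secures the first two, and the last holds because the terminal alkyne is the only unhindered electron-poor pi bond.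

Step 10
Reactants: 17 2-[3-hydroxy-4-methoxy-5-(3-methylbut-2-enyl)phenyl]-5,7-bis(methoxymethoxy)-8-(3-methylbut-2-enyl)-4H-chromen-4-one
Product: 18 5,7-dihydroxy-2-[3-hydroxy-4-methoxy-5-(3-methylbut-2-enyl)phenyl]-8-(3-methylbut-2-enyl)-4H-chromen-4-one (target)
Conditions: conc. HCl (cat.), MeOH, 45 °C
Reagents that add atoms: none
Why: Acid-catalysed acetal exchange with methanol removes both MOM groups (the peri O5 group first) under the dilute conditions that C-prenylated flavonoids routinely survive, short exposure keeps the C8 prenyl group from closing onto O7, and the ring B prenyl group has no free ortho hydroxyl to close onto.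

Compound list
1 | 2,4,6-trihydroxyacetophenone | CC(=O)c1c(O)cc(O)cc1O | starting material
2 | prenyl bromide (1-bromo-3-methylbut-2-ene) | CC(C)=CCBr | starting material
3 | 1-[2,4,6-trihydroxy-3-(3-methylbut-2-enyl)phenyl]ethanone | CC(=O)c1c(O)cc(O)c(CC=C(C)C)c1O | intermediate
4 | 1-[2-hydroxy-4,6-bis(methoxymethoxy)-3-(3-methylbut-2-enyl)phenyl]ethanone | CC(=O)c1c(O)c(CC=C(C)C)c(OCOC)cc1OCOC | intermediate
5 | diethyl oxalate | CCOC(=O)C(=O)OCC | starting material
6 | ethyl 4-[2-hydroxy-4,6-bis(methoxymethoxy)-3-(3-methylbut-2-enyl)phenyl]-2,4-dioxobutanoate | CCOC(=O)C(=O)CC(=O)c1c(O)c(CC=C(C)C)c(OCOC)cc1OCOC | intermediate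
7 | ethyl 2-hydroxy-5,7-bis(methoxymethoxy)-8-(3-methylbut-2-enyl)-4-oxochromane-2-carboxylate (racemic) | CCOC(=O)C1(O)CC(=O)c2c(OCOC)cc(OCOC)c(CC=C(C)C)c2O1 | intermediate
8 | ethyl 5,7-bis(methoxymethoxy)-8-(3-methylbut-2-enyl)-4-oxo-4H-chromene-2-carboxylate | CCOC(=O)c1cc(=O)c2c(OCOC)cc(OCOC)c(CC=C(C)C)c2o1 | intermediate
9 | 2-(hydroxymethyl)-5,7-bis(methoxymethoxy)-8-(3-methylbut-2-enyl)-4H-chromen-4-one | OCc1cc(=O)c2c(OCOC)cc(OCOC)c(CC=C(C)C)c2o1 | intermediate
10 | 5,7-bis(methoxymethoxy)-8-(3-methylbut-2-enyl)-4-oxo-4H-chromene-2-carbaldehyde | O=Cc1cc(=O)c2c(OCOC)cc(OCOC)c(CC=C(C)C)c2o1 | intermediate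
11 | 2-ethynyl-5,7-bis(methoxymethoxy)-8-(3-methylbut-2-enyl)-4H-chromen-4-one | C#Cc1cc(=O)c2c(OCOC)cc(OCOC)c(CC=C(C)C)c2o1 | intermediate
12 | 3,4-dibromofuran | Brc1cocc1Br | starting material
13 | 3-bromo-4-lithiofuran | [Li]c1cocc1Br | intermediate
14 | 3-bromo-4-(3-methylbut-2-enyl)furan | CC(C)=CCc1cocc1Br | intermediate
15 | 3-methoxy-4-(3-methylbut-2-enyl)furan | COc1cocc1CC=C(C)C | intermediate
16 | 2-[5-methoxy-6-(3-methylbut-2-enyl)-7-oxabicyclo[2.2.1]hepta-2,5-dien-2-yl]-5,7-bis(methoxymethoxy)-8-(3-methylbut-2-enyl)-4H-chromen-4-one (racemic, oxygen bridge between future C3' and C6') | COC1=C(CC=C(C)C)C2OC1C=C2c1cc(=O)c2c(OCOC)cc(OCOC)c(CC=C(C)C)c2o1 | intermediate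
17 | 2-[3-hydroxy-4-methoxy-5-(3-methylbut-2-enyl)phenyl]-5,7-bis(methoxymethoxy)-8-(3-methylbut-2-enyl)-4H-chromen-4-one | COc1c(O)cc(-c2cc(=O)c3c(OCOC)cc(OCOC)c(CC=C(C)C)c3o2)cc1CC=C(C)C | intermediate
18 | 5,7-dihydroxy-2-[3-hydroxy-4-methoxy-5-(3-methylbut-2-enyl)phenyl]-8-(3-methylbut-2-enyl)-4H-chromen-4-one | COc1c(O)cc(-c2cc(=O)c3c(O)cc(O)c(CC=C(C)C)c3o2)cc1CC=C(C)C | target

Total step count: 10. Longest linear sequence: 8 (steps 1–6, 9 and 10). The furan arm (steps 7 and 8) runs in parallel.

Steps most likely to fail

Step 9. The cycloaddition may be too slow to compete with cycloreversion and with thermal or acid-induced decay of the furan. The first C–C bond may also be followed by proton loss (conjugate alkenylation of the furan) instead of ring closure. The fallback gives up the ring synthesis and assembles the flavone classically, setting out from 4 and coming back at 18. Purchased methyl 3-bromo-4,5-dihydroxybenzoate is methylated at the more acidic O4 (MeI, Li2CO3, DMF) to methyl 3-bromo-5-hydroxy-4-methoxybenzoate F1. This is protected (MOMCl, K2CO3, acetone) as methyl 3-bromo-4-methoxy-5-(methoxymethoxy)benzoate F2. Stille coupling with tributyl(3-methylbut-2-enyl)stannane and Pd(PPh3)4 in DMF gives methyl 4-methoxy-3-(methoxymethoxy)-5-(3-methylbut-2-enyl)benzoate F3. Claisen condensation of 4 with this ester (NaH, THF, reflux) gives the 1,3-diaryl-1,3-diketone F4. Warm methanolic HCl then closes the pyrone ring and removes all three MOM groups in one operation to give 18.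

Step 6. The lithiated diazo reagent may attack the pyrone ring in competition with the aldehyde, and surplus reagent may undergo dipolar cycloaddition to the freshly formed activated alkyne. The fallback replaces the diazo homologation by an olefination and elimination sequence without any strong nucleophile, setting out from 10 and coming back at 11. Ramirez olefination (CBr4, PPh3, CH2Cl2, 0 °C) gives the 2-(2,2-dibromovinyl)chromone F5. Stereoselective hydrogenolysis of the bromine trans to the chromone (Bu3SnH, Pd(PPh3)4, PhMe, rt) gives the (Z)-2-(2-bromovinyl)chromone F6. Anti elimination with DBU in CH2Cl2 then delivers 11.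

Step 8. The C–O coupling may be sluggish. Long heating in methoxide then allows protodebromination and base-induced migration of the side-chain double bond, and the volatile, acid-labile product may be lost on isolation. The fallback reverses the order of bond formation, so that the hot methoxide step is done before any prenyl group is present. It sets out from 12 and comes back at 15. Mono-methoxylation of the symmetrical dibromide (NaOMe 1.2 equiv, CuBr cat., MeOH–NMP, 100 °C; the first methoxy group slows the second substitution) gives 3-bromo-4-methoxyfuran F7. Bromine–lithium exchange (n-BuLi, Et2O, −78 °C) gives 3-lithio-4-methoxyfuran F8. Allylation with 2 under CuBr·SMe2 catalysis gives 15.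

Further compounds
F1 | step 9 | methyl 3-bromo-5-hydroxy-4-methoxybenzoate | COC(=O)c1cc(O)c(OC)c(Br)c1
F2 | step 9 | methyl 3-bromo-4-methoxy-5-(methoxymethoxy)benzoate | COCOc1cc(C(=O)OC)cc(Br)c1OC
F3 | step 9 | methyl 4-methoxy-3-(methoxymethoxy)-5-(3-methylbut-2-enyl)benzoate | COCOc1cc(C(=O)OC)cc(CC=C(C)C)c1OC
F4 | step 9 | 1-[2-hydroxy-4,6-bis(methoxymethoxy)-3-(3-methylbut-2-enyl)phenyl]-3-[4-methoxy-3-(methoxymethoxy)-5-(3-methylbut-2-enyl)phenyl]propane-1,3-dione | COCOc1cc(C(=O)CC(=O)c2c(O)c(CC=C(C)C)c(OCOC)cc2OCOC)cc(CC=C(C)C)c1OC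
F5 | step 6 | 2-(2,2-dibromovinyl)-5,7-bis(methoxymethoxy)-8-(3-methylbut-2-enyl)-4H-chromen-4-one | BrC(Br)=Cc1cc(=O)c2c(OCOC)cc(OCOC)c(CC=C(C)C)c2o1
F6 | step 6 | 2-[(Z)-2-bromovinyl]-5,7-bis(methoxymethoxy)-8-(3-methylbut-2-enyl)-4H-chromen-4-one | Br/C=C\c1cc(=O)c2c(OCOC)cc(OCOC)c(CC=C(C)C)c2o1
F7 | step 8 | 3-bromo-4-methoxyfuran | COc1cocc1Br
F8 | step 8 | 3-lithio-4-methoxyfuran | [Li]c1cocc1OC
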